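The 1-aryltetralin hides two C6–C3 isoeugenol skeletons: fused ring A with the chain C4–C3–CH3, and pendant ring C with the chain C1–C2–CH3. Only C2–C3 and C1–C8a tie them together, so these two bonds are disconnected. One photoredox radical-cation [4+2] of two propenylarenes should make both bonds, close ring B, set C1, C2 and C3 all-trans and create the C4 methylene without net redox change. The partner to be oxidised already bears the enantiopure erythro side chain (from ethyl (S)-lactate). Its ring D phenol is an acetate and C7' a silyl ether, leaving the ring C styrene as the only easily oxidised site. The neutral partner is (E)-isoeugenyl acetate.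

Key step: step 7

Numbering: tetralin C1–C8a (C1 bears ring C, C4 is the methylene, C8a is para to the ring A methoxy group). Ring A is the fused arene, ring B the new carbocycle, ring C the aryl group at C1 and ring D the guaiacyl ring of the side chain. C7' is the benzylic carbinol carbon and C8' the ether-bearing carbon. The target reads C1 S, C2 S, C3 R (aryl and both methyl groups all-trans) and C7' S, C8' R (erythro).

Protecting-group logic: an aryl silyl ether on ring D would leave a second electron-rich arene next to an ionisable benzylic C–O bond under strongly oxidising, transiently acidic conditions, so ring D is switched to an acetate before the key step. C7' stays a silyl ether, because a benzylic ester para to a liberated phenolate would be expelled through a quinone methide at the end.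

Assumption: which antipode of the chiral anion leads to the (1S,2S,3R) series cannot be predicted and is to be settled by testing both. Should induction be weak, the cycloadduct is parted from its all-trans (1R,2R,3S) diastereomer by chromatography, which the enantiopure side chain makes possible.

Step 1
Reactants: 1 4-bromo-2-methoxyphenol
Product: 2 (4-bromo-2-methoxyphenoxy)(tert-butyl)dimethylsilane
Conditions: TBSCl, imidazole, DMF, rt
Reagents that add atoms: tert-butyldimethylsilyl chloride, CC(C)(C)[Si](C)(C)Cl
Why: Imidazole-promoted O-silylation of a phenol is routine and removes the acidic proton that would otherwise quench the organolithium made in step 4, and no stereocentre is involved.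

Step 2
Reactants: 3 (E)-isoeugenol; 4 ethyl (S)-lactate
Product: 5 ethyl (R)-2-{2-methoxy-4-[(E)-prop-1-enyl]phenoxy}propanoate
Conditions: PPh3, DIAD, THF, 0 °C to rt
Reagents that add atoms: none
Why: Mitsunobu etherification, in which the phenol displaces the oxyphosphonium-activated secondary hydroxyl of the α-hydroxy ester in an SN2 process with inversion, so that the (S)-carbinol carbon becomes C8' with the required R configuration.

Step 3
Reactants: 5 ethyl (R)-2-{2-methoxy-4-[(E)-prop-1-enyl]phenoxy}propanoate
Product: 6 (R)-2-{2-methoxy-4-[(E)-prop-1-enyl]phenoxy}propanal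
Conditions: i-Bu2AlH (1.1 equiv), CH2Cl2, −78 °C; MeOH, then aq. potassium sodium tartrate
Reagents that add atoms: none
Why: Partial ester reduction, in which the aluminium hemiacetal formed from an α-oxygenated ester at −78 °C is stable until the quench, so the reaction should stop at the aldehyde, which is used crude and at once to keep C8' intact.

Step 4
Reactants: 2 (4-bromo-2-methoxyphenoxy)(tert-butyl)dimethylsilane; 6 (R)-2-{2-methoxy-4-[(E)-prop-1-enyl]phenoxy}propanal
Product: 8 (1S,2R)-1-[4-(tert-butyldimethylsilyloxy)-3-methoxyphenyl]-2-{2-methoxy-4-[(E)-prop-1-enyl]phenoxy}propan-1-ol (erythro; C7' S; C8' R), via aryllithium 7 (not isolated)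
Conditions: 2, n-BuLi, THF, −78 °C; then 6, −78 °C; aq. NH4Cl
Reagents that add atoms: n-butyllithium, [Li]CCCC (supplies only the lithium of 7)
Why: Bromine–lithium exchange followed by 1,2-addition under polar Felkin–Anh (non-chelation) control, in which lithium in THF is not chelated by the weakly basic aryloxy oxygen, the C8'–O bond stands perpendicular to the carbonyl group and the aryl group arrives anti to it past the C8' hydrogen, which sets C7' as S (erythro), the minor epimer being removed by chromatography.

Step 5
Reactants: 8 erythro carbinol (1S,2R)
Product: 9 bis-TBS ether of the erythro 8-O-4 isoeugenol dimer (C7' S; C8' R; silyl ethers at C7' and on the ring D phenol)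
Conditions: TBSOTf, 2,6-lutidine, CH2Cl2, 0 °C
Reagents that add atoms: tert-butyldimethylsilyl triflate, CC(C)(C)[Si](C)(C)OS(=O)(=O)C(F)(F)F
Why: Silyl triflate and a hindered pyridine base silylate a hindered secondary benzylic alcohol without touching the C–O bond, so C7' is retained, and a silyl ether is chosen because, unlike an ester, it cannot be expelled once the para phenol of ring D is set free.

Step 6
Reactants: 9 bis-TBS ether of the erythro 8-O-4 isoeugenol dimer
Product: 11 4-[(1S,2R)-1-(tert-butyldimethylsilyloxy)-2-{2-methoxy-4-[(E)-prop-1-enyl]phenoxy}propyl]-2-methoxyphenyl acetate, via tetrabutylammonium phenoxide 10 (not isolated)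
Conditions: TBAF (1.0 equiv), THF, −20 °C; then Ac2O, −20 °C to rt
Reagents that add atoms: acetic anhydride, CC(=O)OC(C)=O; tetrabutylammonium fluoride, [F-].CCCC[N+](CCCC)(CCCC)CCCC (supplies only the cation of 10)
Why: Fluoride cleaves the aryl silyl ether much faster than the secondary alkyl silyl ether because phenoxide is the better leaving group on silicon, and in-flask O-acetylation of the phenoxide then gives the aryl acetate that raises the oxidation potential of ring D and weakens its push on the C7'–O bond.

Step 7
Reactants: 11 ring D acetate, C7' TBS ether of the erythro 8-O-4 dimer; 12 (E)-isoeugenyl acetate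
Product: 13 4-[(1S,2R)-2-{4-[(1S,2S,3R)-7-acetoxy-6-methoxy-2,3-dimethyl-1,2,3,4-tetrahydronaphthalen-1-yl]-2-methoxyphenoxy}-1-(tert-butyldimethylsilyloxy)propyl]-2-methoxyphenyl acetate (all-trans tetralin)
Conditions: 9-mesityl-10-methylacridinium salt of a BINOL-derived N-triflyl imidodiphosphorimidate (IDPi) anion (5 mol %), (PhS)2 (20 mol %), 12 (8 equiv), CH2Cl2–toluene, −30 °C, 450 nm LED, N2; 11 added by syringe pump over 12 h
Reagents that add atoms: none
Why: Proposed new method: the excited acridinium removes one electron from the ring C propenyl group of 11 (the lowest oxidation potential in the flask, also reached by hole transfer from any oxidised 12), the β-carbon of neutral 12 bonds to the β-carbon of this radical cation (C2–C3), and in the resulting 1,4-distonic species the charge rests at C1 beside the para-alkoxy ring C while the spin rests at C4. Ring B closes by intramolecular Friedel–Crafts alkylation, C8a of ring A (para to its methoxy group) attacking the C1 cation through a six-membered chair-like transition state; loss of the C8a proton rearomatises ring A, thiophenol formed from (PhS)2 hands a hydrogen atom to the C4 radical, and the thiyl radical takes the electron back from the acridinyl radical, so the sum is redox-neutral. The closest known reaction types are the acridinium/disulfide formal [4+2] dimerisation of styrenes to 1-aryltetralins and the chiral-counteranion photoredox [2+2] cycloaddition of styrene radical cations; new here are the union of two different β-methylstyrenes and control of the absolute sense by the anion. C2 and C3 arise in the C2–C3 bond formation, their trans relation because this bond forms reversibly and only the array with both methyl groups equatorial closes easily, and their absolute sense from the IDPi anion held in a contact ion pair in the cold, weakly polar medium, whereas C1 is set in the ring closure with ring C equatorial and trans to the C2 methyl. Hetero-coupling is favoured over self-coupling by the acetoxy groups on rings A and D (which leave the ring C styrene as the only low-potential donor), by the excess of 12 and by the slow addition of 11, and the direction of closure follows because ring C stabilises the cation far better than acetoxy-bearing ring A, whose carbon para to methoxy then lies in six-ring reach. Cyclobutane adducts should be reopened by renewed oxidation, so that material drains into the tetralin, which cannot revert.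

Step 8
Reactants: 13 protected all-trans tetralin
Product: 14 C7' TBS ether of the target (both phenols free; C1 S; C2 S; C3 R; C7' S; C8' R)
Conditions: K2CO3 (cat.), MeOH, 0 °C to rt
Reagents that add atoms: none
Why: Base-catalysed transesterification removes both aryl acetates, which are activated esters, while the silyl ether at C7' and all five stereocentres, none of them acidic or attached to a leaving group, are untouched.

Step 9
Reactants: 14 C7' TBS ether of the target
Product: 15 target, (6R,7S,8S)-8-(4-{[(1S,2R)-1-hydroxy-1-(4-hydroxy-3-methoxyphenyl)propan-2-yl]oxy}-3-methoxyphenyl)-3-methoxy-6,7-dimethyl-5,6,7,8-tetrahydronaphthalen-2-ol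
Conditions: TBAF, AcOH, THF, rt
Reagents that add atoms: none
Why: Fluoride-induced desilylation breaks the Si–O and not the C–O bond, so C7' keeps its configuration, and the acetic acid buffer keeps the phenols protonated and so shuts off quinone methide formation.

Compound list
1 | 4-bromo-2-methoxyphenol | COc1cc(Br)ccc1O | starting material
2 | (4-bromo-2-methoxyphenoxy)(tert-butyl)dimethylsilane | COc1cc(Br)ccc1O[Si](C)(C)C(C)(C)C | intermediate
3 | (E)-isoeugenol | COc1cc(/C=C/C)ccc1O | starting material
4 | ethyl (S)-lactate | CCOC(=O)[C@H](C)O | starting material
5 | ethyl (R)-2-{2-methoxy-4-[(E)-prop-1-enyl]phenoxy}propanoate | CCOC(=O)[C@@H](C)Oc1ccc(/C=C/C)cc1OC | intermediate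
6 | (R)-2-{2-methoxy-4-[(E)-prop-1-enyl]phenoxy}propanal | O=C[C@@H](C)Oc1ccc(/C=C/C)cc1OC | intermediate
7 | 4-(tert-butyldimethylsilyloxy)-3-methoxyphenyllithium (not isolated) | [Li]c1ccc(O[Si](C)(C)C(C)(C)C)c(OC)c1 | intermediate
8 | (1S,2R)-1-[4-(tert-butyldimethylsilyloxy)-3-methoxyphenyl]-2-{2-methoxy-4-[(E)-prop-1-enyl]phenoxy}propan-1-ol | COc1cc([C@H](O)[C@@H](C)Oc2ccc(/C=C/C)cc2OC)ccc1O[Si](C)(C)C(C)(C)C | intermediate
9 | bis-TBS ether of the erythro (7'S,8'R) 8-O-4 isoeugenol dimer | COc1cc([C@H](O[Si](C)(C)C(C)(C)C)[C@@H](C)Oc2ccc(/C=C/C)cc2OC)ccc1O[Si](C)(C)C(C)(C)C | intermediate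
10 | tetrabutylammonium phenoxide of ring D, C7' TBS ether (not isolated) | COc1cc([C@H](O[Si](C)(C)C(C)(C)C)[C@@H](C)Oc2ccc(/C=C/C)cc2OC)ccc1[O-].CCCC[N+](CCCC)(CCCC)CCCC | intermediate
11 | 4-[(1S,2R)-1-(tert-butyldimethylsilyloxy)-2-{2-methoxy-4-[(E)-prop-1-enyl]phenoxy}propyl]-2-methoxyphenyl acetate | COc1cc([C@H](O[Si](C)(C)C(C)(C)C)[C@@H](C)Oc2ccc(/C=C/C)cc2OC)ccc1OC(C)=O | intermediate
12 | (E)-isoeugenyl acetate | COc1cc(/C=C/C)ccc1OC(C)=O | starting material
13 | protected target: all-trans (1S,2S,3R)-tetralin, ring A acetate, ring D acetate, C7' TBS ether | COc1cc([C@H](O[Si](C)(C)C(C)(C)C)[C@@H](C)Oc2ccc([C@H]3c4cc(OC(C)=O)c(OC)cc4C[C@@H](C)[C@@H]3C)cc2OC)ccc1OC(C)=O | intermediate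
14 | C7' TBS ether of the target | COc1cc([C@H](O[Si](C)(C)C(C)(C)C)[C@@H](C)Oc2ccc([C@H]3c4cc(O)c(OC)cc4C[C@@H](C)[C@@H]3C)cc2OC)ccc1O | intermediate
15 | CID53359464 | COc1cc([C@H](O)[C@@H](C)Oc2ccc([C@H]3c4cc(O)c(OC)cc4C[C@@H](C)[C@@H]3C)cc2OC)ccc1O | target

Total step count: 9. Longest linear sequence: 8 (steps 2 to 9, from (E)-isoeugenol and ethyl (S)-lactate).

Steps most likely to fail

Step 7. Self-coupling of the electron-rich partner may outrun hetero-coupling. The ring may also close in the reverse direction (ring C onto C4), the reaction may stall at the four-membered ring, or the anion may discriminate the faces poorly. The fallback uses known reaction types only, sets out from 11 and 12 and returns at 13.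
- The two alkenes are first joined only as far as a cyclobutane by a crossed radical-cation [2+2] photocycloaddition under a milder photooxidant. Suitable catalysts are Ru(bpm)3(BArF4)2 (bpm = 2,2'-bipyrimidine, BArF4 = tetrakis[3,5-bis(trifluoromethyl)phenyl]borate) or, for absolute control, a thioxanthylium IDPi ion pair.
- Such a catalyst keeps self-dimerisation of 11 reversible but does not reopen the less easily oxidised crossed adduct, the all-trans crossed cyclobutane F1.
- Hydrogenolysis (H2, Pd/C, EtOAc) of the strained, doubly benzylic C1–C4 bond gives the (2R,3R)-2,3-dimethyl-1,4-diarylbutane F2.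
- DDQ (1 equiv, CH2Cl2, 0 °C) then abstracts hydride from the C1 methylene, the only electron-rich benzylic site because rings A and D are acetates.
- Ring A traps the cation in the same chair-like Friedel–Crafts closure, which gives 13.

Step 4. Facial selectivity in the carbonyl addition may be poor. The fallback sets out from the carbinol mixture containing 8 and returns at 8.
- Dess–Martin oxidation (NaHCO3-buffered, CH2Cl2) erases C7' and gives the (R)-α-aryloxy ketone F3.
- Reduction with Zn(BH4)2 in Et2O at low temperature runs through a zinc chelate between the carbonyl oxygen and the guaiacyl ether oxygens.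
- Hydride then arrives from the face of the C8' hydrogen, and this chelation-controlled delivery gives the same (7'S,8'R) carbinol 8. C7' is thus set by C–H rather than C–C bond formation.

Step 3. The ester may be over-reduced, and the α-stereocentre may epimerise during work-up of the aldehyde. The fallback sets out from 5 and returns at 6. Exhaustive reduction with LiBH4 (THF) gives the configurationally robust (R)-2-aryloxypropan-1-ol F4, which can be purified and stored. Buffered Dess–Martin oxidation immediately before step 4 delivers 6 under neutral conditions.

Further compounds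
F1 | step 7 | (1R,2R,3S,4S)-all-trans cyclobutane: position 1 ring C aryl with the side chain of 11, position 2 4-acetoxy-3-methoxyphenyl, positions 3 and 4 methyl | COc1cc([C@H](O[Si](C)(C)C(C)(C)C)[C@@H](C)Oc2ccc([C@H]3[C@H](c4ccc(OC(C)=O)c(OC)c4)[C@@H](C)[C@@H]3C)cc2OC)ccc1OC(C)=O
F2 | step 7 | (2R,3R)-2,3-dimethyl-1,4-diarylbutane: C1 on ring C with the side chain of 11, C4 on 4-acetoxy-3-methoxyphenyl | COc1cc([C@H](O[Si](C)(C)C(C)(C)C)[C@@H](C)Oc2ccc(C[C@@H](C)[C@H](C)Cc3ccc(OC(C)=O)c(OC)c3)cc2OC)ccc1OC(C)=O
F3 | step 4 | (R)-1-[4-(tert-butyldimethylsilyloxy)-3-methoxyphenyl]-2-{2-methoxy-4-[(E)-prop-1-enyl]phenoxy}propan-1-one | COc1cc(C(=O)[C@@H](C)Oc2ccc(/C=C/C)cc2OC)ccc1O[Si](C)(C)C(C)(C)C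
F4 | step 3 | (R)-2-{2-methoxy-4-[(E)-prop-1-enyl]phenoxy}propan-1-ol | OC[C@@H](C)Oc1ccc(/C=C/C)cc1OC
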